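Begin with the flat column. Side product in cedar holds near 6.02%, and the last two alder readings give 3.50%.

| setting | cedar | alder | south | north-west | south-east | west |
|---|---|---|---|---|---|---|
| substrate | 20 mM | 20 mM | 20 mM | 20 mM | 20 mM | 20 mM |
| partner | 4 equiv | 8 equiv | 4.00 equiv (fed, over 2.5 min) | 4.00 equiv (fed, over 2.5 min) | 4.00 equiv | 4.00 equiv |
| second reagent | 1.5 equiv | 1.5 equiv | 1.50 equiv | 1.50 equiv | 1.50 equiv | 1.50 equiv (fed, over 2.5 min) |
| capture agent | 20 mM | 20 mM | 20.0 mM | 20.0 mM | 20.0 mM | 20.0 mM |
| temperature | 25 °C | 25 °C | 25 °C |  |  | 25 °C |
| remark | run made earlier | run made earlier | all else is in the flask from the start; the feed brings no volume worth counting | the addition at −15 °C, then warmed to 25 °C; the feed brings no volume worth counting | everything together at the start at −15 °C, warmed to 25 °C at 2.5 min | all else is in the flask from the start; the feed brings no volume worth counting |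
| time |  |  | 6.0 min | 6.0 min | 6.0 min | 6.0 min |

cedar run (percent of the substrate charged)

| time / min | target / % | side product / % |
|---|---|---|
| 1.33 | 31.3 | 5.7 |
| 2.50 | 31.9 | 4.6 |
| 4.00 | 23.7 | 7.0 |
| 5.00 | 21.8 | 7.2 |
| 6.00 | 14.8 | 5.6 |

alder run (percent of the substrate charged)

| time / s | target / % | side product / % |
|---|---|---|
| 10.0 | 8.7 | 0.6 |
| 15.0 | 14.1 | 0.8 |
| 20.0 | 18.6 | 1.8 |
| 30.0 | 29.0 | 3.5 |
| 40.0 | 33.1 | 3.5 |

(each reading ± 1 percentage point)

- amounts and yields of target count crystals too
- given per volume of solution although it is solid: crystals
- the analysis behind the earlier runs scatters by 1 percentage point, standard deviation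
- on the list of suspects stand: substrate + partner -> open intermediate; second reagent + open intermediate <-> target; substrate + second reagent -> side product; open intermediate + capture agent -> trapped intermediate; crystals <-> target
- the earlier runs do not show what temperature does; that part of a forecast is a guess

- the best flask by share of target in target plus side product; "all alike" if 1.5 percentage points covers them all (south / north-west / south-east / west / all alike)
- share of target in target plus side product at the end, south
- share of target in target plus side product at the end, north-west
- share of target in target plus side product at the end, south-east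
- share of target in target plus side product at the end, west

Substrate has two exits: partner and second reagent. So compare two times. One is the life of substrate against partner at the cedar charge. The other is the life of substrate against second reagent at full charge. Each exit is pseudo-first-order while its reagent stays near charge, so side product over the rest equals the first life over the second. That ratio is the selectivity factor.

Work in powers of ten. Cedar gives the ratio 15.6, exponent 1.19. Alder gives exponent 1.44. The step is 0.247, and going from 4 equiv to 8 equiv of partner should give 0.301. Second reagent is the same in both.

Now find a clock. Alder reads 1.8% at 20.0 s, about half of its plateau. Take that as a half-life, a rough reading. Scaled to the cedar charge, the partner life is 0.962 min. So 15.0 min is the life of substrate against second reagent at full charge.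

Side product is then exposure over that life. Feed partner in south and exposure grows. Substrate stands until the ramp has given it one partner life, 2.19 min, longer than in cedar. South reckons at 14.6% side product, above cedar. So expect the share in south to suffer. Temperature stays a guess.

The forecast gives all alike, with south 60%, north-west 79%, south-east 80% and west 72%, on the ground that “slow partner feed leaves substrate exposed to second reagent”.

The flask gives south-east as best at 86.8%, with north-west 83.9%, west 84.8% and south 42.8%.

    substrate + partner → open intermediate (k = 0.330 L mol⁻¹ s⁻¹, Ea = 37.0 kJ mol⁻¹)
    second reagent + open intermediate ⇌ target (K = 15.0 L mol⁻¹, k = 2.60 L mol⁻¹ s⁻¹, Ea = 41.0 kJ mol⁻¹, ΔH = −62.0 kJ mol⁻¹)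
    substrate + second reagent → side product (k = 0.0570 L mol⁻¹ s⁻¹, Ea = 62.0 kJ mol⁻¹)
    open intermediate + capture agent → trapped intermediate (k = 1.50 L mol⁻¹ s⁻¹, Ea = 50.0 kJ mol⁻¹)
    crystals ⇌ target, rate k5*(cs5 - [target]) while solid is left; crystals form when [target] > cs5 (solubility = 0.760 mM, k = 0.410 s⁻¹)
    (constants at 25 °C)

South holds 14.5% side product at 6.00 min, against the 14.6% reckoned from the life of 15.0 min. Put the same life to west, where second reagent is fed instead. In one partner life the feed delivers the fraction 0.385 of its charge, so the reckoning is 2.46%. West holds 1.87% side product at 6.00 min.

The runs are calculated from invented constants; noise was put on by code.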